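Numbering used throughout: isoflavan numbering (O1, C2, C3, C4, C4a, C5–C8, C8a for the chroman; C1'–C6' for ring B). TIPS = triisopropylsilyl, Piv = 2,2-dimethylpropanoyl.

## The problem

Manuifolin E (19) is a (3R)-isoflavan: ring A is fused to the pyran ring C, and the resorcinol-type ring B hangs on C3, so that O1–C2–C3–C4 is the only sp3 bridge between the two arenes. C3 is the single stereocentre. It has no neighbour that could relay its configuration, so a catalyst or reagent must set it, and in any precursor with a carbonyl at C2 it is an acidic benzylic α-position that epimerises easily. Each arene carries a 1,1-dimethylallyl group (at C6 and at C5') ortho to a free phenol. These are quaternary benzylic carbons with a terminal vinyl group, and they would not survive hydrogenation, carbenoids or strong acid, which closes the neighbouring phenol onto the alkene. The three phenols O7, O2' and O4' must be told apart: O7 and O4' are the handles for the C5 units, whereas O2' must stay out of that chemistry and must not compete with O1 for C2 when ring C is closed. The enabling feature is that O2' sits on the ring B carbon next to C1'. As a benzyl ether of the future C4 (ring A–CH2–O2') it holds a C4–H bond in a 1,5 relationship to a carbene centre at C3, so a single catalytic C–H insertion can form C3–C4 and set C3 while O2' is masked in a ring.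

## Retrosynthesis

**19 back to 17.** The last operation on 19 is removal of an O2' pivalate from 18. In 18 the two aryl–C(quaternary) bonds (C6–C and C5'–C) are cut together by a twofold aromatic Claisen transform, leading to the bis(prenyl ether) 17. Direct C-alkylation of a free polyphenol would give linear prenyl groups with poor site control, and the C5 units cannot be carried from earlier because they would not survive the carbenoid step or the hydrogenolysis. Precursor 17 has no quaternary carbon and comes from diphenol 15 and two equivalents of prenyl bromide (16). The forward reaction must deliver each group to C6 and C5' and not to the flanked positions C8 and C3', and O2' must carry a group that cannot rearrange, hence the pivalate.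

**15 back to 12.** Diphenol 15 arises from bis-silyl ether 14, and 14 from phenol 13 by acylation. In 13 only O2' is free while O7 and O4' are silylated. That pattern is obtained without any selective protection if O2' is released late from a C4–O2' bond, so 13 is traced to the cis-pterocarpan 12 by a retro-hydrogenolysis. This cut is preferred over protecting three similar phenols one by one, and it turns the flexible isoflavan into a rigid tetracycle whose extra ring is removed by hydrogen alone. The forward step must cleave only the doubly activated benzylic C4–O2' bond.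

**12 back to 10.** The O1–C2 bond of 12 is cut to the phenol–alcohol 11 (Mitsunobu transform). Closing ring C on an open isoflavan precursor would let O2' compete by a five-membered closure onto C2, whereas in 11 O2' is tied up in the furan ring and only O1 can react. Diol 11 comes from the ester 10 by a hydride reduction that also removes the O1 pivalate, so C2 is carried at the ester oxidation level and no separate deprotection is needed. The forward reduction must be faster than epimerisation at C3.

**10 back to 9 (key disconnection).** The C3–C4 bond of the cis-2-aryl-2,3-dihydrobenzofuran-3-carboxylate 10 is cut to the aryldiazoacetate 9. The neighbouring cuts are less attractive: C3–C1' would need an asymmetric α-arylation that leaves an epimerisable centre, and C4–C4a would need a Friedel–Crafts alkylation with no handle on C3. The insertion joins the two sp3 carbons directly, sets C3 under catalyst control, and needs only a diazo group and an ether. Precursor 9 is acyclic and achiral. The forward reaction must give the 1,5-insertion with high enantioselectivity under conditions free of base.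

**9 back to 4 and 7.** Diazo transfer links 9 to the arylacetate 8. Cutting the benzylic C4–O2' ether bond of 8 gives the ring A benzylic alcohol 4 and the ring B phenol 7, two arenes of similar size. A redox condensation is asked for, so that no labile benzylic halide has to be isolated.

**4 and 7 back to commercial materials.** Alcohol 4 comes from aldehyde 3 by a non-basic reduction, 3 from 2 by pivaloylation, and 2 from 2,4-dihydroxybenzaldehyde (1) by silylation of the non-chelated hydroxyl. Phenol 7 comes from the methyl ester 6 by silylation of the less hindered hydroxyl, and 6 from 2,4-dihydroxyphenylacetic acid (5). Each protecting group is placed by an inherent difference between the two hydroxyls of a resorcinol.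

## Roads not taken

**Alternative 1:** Twofold Claisen rearrangement as the central step. The cut is at C6–C and C5'–C: heating the 2'-O-SEM 7,4'-bis(prenyl ether) A1 would give 2'-O-SEM manuifolin E A2.
- Merits: both quaternary carbons form without any reagent, the para positions are blocked, and A2 is one deprotection from the target.
- Weak points: the plan says nothing about where the C3 configuration comes from or how O2' alone becomes protected, so an enantioenriched 2'-differentiated isoflavan must be supplied by separate chemistry. Removal of an aryl SEM ether needs hot fluoride or acid, and acid endangers the ortho-(1,1-dimethylallyl)phenols.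
- Comparison: this is not a true rival, because the chosen route ends with the same rearrangement (17 to 18) and shares its regiochemical risk. As a key step it builds two skeletal bonds and both quaternary centres, which is more than the insertion builds. The chosen plan sets against this that its key step settles the two questions left open here (C3 and the singling out of O2'), and that a pivalate on O2' allows a non-acidic final deprotection.

**Alternative 2:** Resorcinol plus 2-arylacrolein annulation. The cuts are C4–C4a and O1–C2. Under a chiral primary amine salt, the prenylated resorcinol A3 would add to the iminium ion of the 2-arylacrolein A4, the enamine would be protonated enantioselectively at C3, and the phenol would close to the lactol A5. Lactol reduction and desilylation would finish the synthesis.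
- Merits: this is the most convergent road. Both 1,1-dimethylallyl groups are already in place, ring C and the stereocentre arise in one step, and the sequence could be about half as long as the chosen one.
- Weak points: C3 of A5 is α to a masked aldehyde and bears an aryl group, so the lactol, hydroxy aldehyde and enol equilibria can erase the configuration under the amine and acid conditions that create it. Enantioselective protonation next to a 2,6-disubstituted aryl ring is hard to control. The resorcinol can react at two ring positions. Reduction of the lactol needs a silane with acid, which threatens the ortho-(1,1-dimethylallyl)phenols. A3 and A4 each need a Claisen rearrangement of their own, so that risk is only moved.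
- Comparison: this road is better in step economy and convergency if it works. The chosen plan sets against it a stereocentre that is configurationally secure after one hydride step and a key step with close precedent.

**Alternative 3:** Conjunctive cross-coupling. The cuts are C3–C1' and C4–C4a. The ate complex of vinylboronic acid pinacol ester A6 and the ring B aryllithium A7 would react with the ring A aryl bromide A8 under Pd(OAc)2 and a chiral MandyPhos ligand to give the secondary boronate A9. One-carbon (Matteson) homologation and oxidation would give C2–OH, followed by debenzylation, Mitsunobu closure and the prenylation and Claisen endgame.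
- Merits: two C–C bonds and the stereocentre form in one catalytic step from simple aryl halides. O2' is differentiated from the start. C3 is never adjacent to a carbonyl, so it cannot epimerise. The step count is comparable or slightly lower.
- Weak points: both aryl partners carry ortho-alkoxy groups, which is demanding for the metallate shift and for enantiocontrol. The electron-rich benzylic boronate A9 is prone to protodeboronation. It must still be homologated at a hindered secondary carbon, because boron sits on C3 and not on C2. The endgame risks are the same.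
- Comparison: this road is equal or better in convergency and in configurational stability. The chosen plan sets against it a key step whose precedent covers oxygenated benzyl ethers of aryldiazoacetates closely, an ester that already is C2 at the right position, and inexpensive reagents on both branches.

Key step: step 8

Assumption: the sense of induction of Rh2(S-PTTL)4 on 9 is taken to follow that of the parent ortho-benzyloxy aryldiazoacetates, giving the (2R,3S) ester. If the opposite sense were found, the enantiomeric catalyst from D-tert-leucine would be used with no other change.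

## Route

Step 1
Reactants: 1 2,4-dihydroxybenzaldehyde
Product: 2 2-hydroxy-4-(triisopropylsilyloxy)benzaldehyde
Conditions: TIPSCl (1.05 equiv), imidazole, CH2Cl2, 0 °C to rt
Reagents that add atoms: triisopropylsilyl chloride, CC(C)[Si](Cl)(C(C)C)C(C)C
Why: Phenol silylation; the 2-hydroxyl is held in a hydrogen bond to the formyl group and is the poorer nucleophile, so one equivalent of the bulky silyl chloride goes to O4 (the future O7).

Step 2
Reactants: 2 2-hydroxy-4-(triisopropylsilyloxy)benzaldehyde
Product: 3 2-formyl-5-(triisopropylsilyloxy)phenyl pivalate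
Conditions: PivCl, Et3N, DMAP (cat.), CH2Cl2, 0 °C to rt
Reagents that add atoms: pivaloyl chloride, CC(C)(C)C(Cl)=O
Why: DMAP-catalysed O-acylation of the remaining phenol; the pivalate on the future O1 is chosen because it later falls in the same hydride step that reduces the ester.

Step 3
Reactants: 3 2-formyl-5-(triisopropylsilyloxy)phenyl pivalate
Product: 4 2-(hydroxymethyl)-5-(triisopropylsilyloxy)phenyl pivalate
Conditions: BH3·SMe2, THF, 0 °C; then MeOH
Reagents that add atoms: none
Why: Borane reduction of an aryl aldehyde proceeds through a neutral alkoxyborane and not a free alkoxide, which avoids the 1,5 O-to-O acyl shift and the quinone methide chemistry known for ortho-acyloxybenzaldehydes under basic borohydride reduction. The aryl ester and the silyl ether are inert to borane at 0 °C.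

Step 4
Reactants: 5 2,4-dihydroxyphenylacetic acid
Product: 6 methyl 2-(2,4-dihydroxyphenyl)acetate
Conditions: MeOH, H2SO4 (cat.), reflux
Reagents that add atoms: methanol, CO
Why: Fischer esterification; in a large excess of methanol the open methyl ester is favoured over the benzofuranone lactone.

Step 5
Reactants: 6 methyl 2-(2,4-dihydroxyphenyl)acetate
Product: 7 methyl 2-[2-hydroxy-4-(triisopropylsilyloxy)phenyl]acetate
Conditions: TIPSCl (1.0 equiv), imidazole, DMF, −20 to 0 °C
Reagents that add atoms: triisopropylsilyl chloride, CC(C)[Si](Cl)(C(C)C)C(C)C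
Why: Sterically controlled monosilylation: the 4-hydroxyl has no ortho substituent whereas the 2-hydroxyl is flanked by the CH2CO2Me group, so the bulky silyl chloride should cap the future O4' and leave the future O2' free.

Step 6
Reactants: 4 2-(hydroxymethyl)-5-(triisopropylsilyloxy)phenyl pivalate; 7 methyl 2-[2-hydroxy-4-(triisopropylsilyloxy)phenyl]acetate
Product: 8 methyl 2-[2-{[2-(pivaloyloxy)-4-(triisopropylsilyloxy)phenyl]methoxy}-4-(triisopropylsilyloxy)phenyl]acetate
Conditions: PPh3, DIAD, THF, 0 °C to rt
Reagents that add atoms: none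
Why: Mitsunobu etherification of a phenol by a primary benzylic alcohol forms the C4–O2' ether under nearly neutral conditions, so no labile electron-rich benzylic halide is isolated and the pivalate has no occasion to migrate.

Step 7
Reactants: 8 methyl 2-[2-{[2-(pivaloyloxy)-4-(triisopropylsilyloxy)phenyl]methoxy}-4-(triisopropylsilyloxy)phenyl]acetate
Product: 9 methyl 2-diazo-2-[2-{[2-(pivaloyloxy)-4-(triisopropylsilyloxy)phenyl]methoxy}-4-(triisopropylsilyloxy)phenyl]acetate
Conditions: p-ABSA, DBU, MeCN, 0 °C to rt
Reagents that add atoms: 4-acetamidobenzenesulfonyl azide, CC(=O)Nc1ccc(cc1)S(=O)(=O)N=[N+]=[N-]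
Why: Regitz diazo transfer to an arylacetate with a sulfonyl azide and an amidine base is the standard entry to aryldiazoacetates; the ArCH2CO2Me position is the only acidic C–H, and pivalate and silyl ethers tolerate DBU.

Step 8
Reactants: 9 methyl 2-diazo-2-[2-{[2-(pivaloyloxy)-4-(triisopropylsilyloxy)phenyl]methoxy}-4-(triisopropylsilyloxy)phenyl]acetate
Product: 10 methyl (2R,3S)-2-[2-(pivaloyloxy)-4-(triisopropylsilyloxy)phenyl]-6-(triisopropylsilyloxy)-2,3-dihydro-1-benzofuran-3-carboxylate (cis)
Conditions: Rh2(S-PTTL)4 (1 mol %), toluene, −60 °C, slow addition of 9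
Reagents that add atoms: none
Why: Rh2(S-PTTL)4, dirhodium tetrakis[N-phthaloyl-(S)-tert-leucinate], should extrude N2 from 9 to give a donor/acceptor rhodium carbenoid at C3, which takes up the C4–H bond in a concerted, asynchronous, hydride-transfer-like transition state and forms C3–C4. The closest known reaction type is the dirhodium-carboxylate-catalysed enantioselective intramolecular C–H insertion of methyl 2-(2-benzyloxyphenyl)-2-diazoacetates to cis-2-aryl-2,3-dihydrobenzofuran-3-carboxylates. The one ring closed is the dihydrofuran, formed by 1,5-insertion through a five-membered transition state comprising C3, C1', C2', O2' and C4. C3 is controlled by the catalyst, whose four phthalimido-tert-leucinate ligands differentiate the two faces of the carbenoid. C4 follows from the insertion geometry, which places the ring A aryl group and the ester cis in the kinetic product, and this centre is erased at step 11. The step needs 1,5-insertion to win over aromatic cycloaddition to ring A, carbene dimerisation and O–H insertion, and it needs the absence of base so that the cis ester does not epimerise. The substrate secures this: the C4–H bonds are activated by the adjacent ether oxygen and the para-silyloxy group, attack of O2' on the carbenoid would give a four-membered ylide, no alkene is present, the ortho-pivaloyloxy group lowers the electron density of ring A, and dilution at low temperature suppresses dimerisation.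

Step 9
Reactants: 10 methyl (2R,3S)-2-[2-(pivaloyloxy)-4-(triisopropylsilyloxy)phenyl]-6-(triisopropylsilyloxy)-2,3-dihydro-1-benzofuran-3-carboxylate
Product: 11 2-[(2R,3R)-3-(hydroxymethyl)-6-(triisopropylsilyloxy)-2,3-dihydro-1-benzofuran-2-yl]-5-(triisopropylsilyloxy)phenol
Conditions: LiAlH4, THF, −20 to 0 °C; aq. potassium sodium tartrate
Reagents that add atoms: none
Why: Hydride reduction of the ester to the primary alcohol (C2) and reductive cleavage of the aryl pivalate (O1–H) occur in one operation. The cold hydride is not basic enough to epimerise C3 before the ester is consumed, after which C3 is no longer acidic (the change of descriptor at C3 is only a change of priorities). Aryl triisopropylsilyl ethers tolerate the reagent at this temperature.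

Step 10
Reactants: 11 2-[(2R,3R)-3-(hydroxymethyl)-6-(triisopropylsilyloxy)-2,3-dihydro-1-benzofuran-2-yl]-5-(triisopropylsilyloxy)phenol
Product: 12 (6aR,11aR)-3,9-bis(triisopropylsilyloxy)-6a,11a-dihydro-6H-[1]benzofuro[3,2-c]chromene (cis-pterocarpan)
Conditions: PPh3, DIAD, THF, 0 °C to rt
Reagents that add atoms: none
Why: Intramolecular Mitsunobu etherification (6-exo-tet displacement at the primary C2 by the O1 phenol) should give the cis-fused pterocarpan. O2' is held in the furan ring, so only O1 can close, and any reversible opening at C4 would funnel back to the cis-fused product without touching C3.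

Step 11
Reactants: 12 (6aR,11aR)-3,9-bis(triisopropylsilyloxy)-6a,11a-dihydro-6H-[1]benzofuro[3,2-c]chromene
Product: 13 2-[(3R)-7-(triisopropylsilyloxy)-3,4-dihydro-2H-chromen-3-yl]-5-(triisopropylsilyloxy)phenol
Conditions: H2 (1 atm), 10% Pd/C, EtOAc–EtOH, rt
Reagents that add atoms: none
Why: Catalytic hydrogenolysis of the doubly activated benzylic C4–O2' bond is the standard opening of pterocarpans to 2'-hydroxyisoflavans. O1–C2 is not benzylic and the silyl ethers are inert, so C4 becomes CH2, O2' is released as the only free phenol and C3 is untouched.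

Step 12
Reactants: 13 2-[(3R)-7-(triisopropylsilyloxy)-3,4-dihydro-2H-chromen-3-yl]-5-(triisopropylsilyloxy)phenol
Product: 14 5-(triisopropylsilyloxy)-2-[(3R)-7-(triisopropylsilyloxy)-3,4-dihydro-2H-chromen-3-yl]phenyl pivalate
Conditions: PivCl, Et3N, DMAP (cat.), CH2Cl2, 0 °C to rt
Reagents that add atoms: pivaloyl chloride, CC(C)(C)C(Cl)=O
Why: DMAP-catalysed acylation of the single free phenol; a pivalate on O2' resists fluoride, carbonate and heat, cannot undergo a sigmatropic shift, and is removable at the end without acid.

Step 13
Reactants: 14 5-(triisopropylsilyloxy)-2-[(3R)-7-(triisopropylsilyloxy)-3,4-dihydro-2H-chromen-3-yl]phenyl pivalate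
Product: 15 5-hydroxy-2-[(3R)-7-hydroxy-3,4-dihydro-2H-chromen-3-yl]phenyl pivalate
Conditions: TBAF, AcOH, THF, 0 °C to rt
Reagents that add atoms: none
Why: Fluoride-induced cleavage of both aryl silyl ethers; acetic acid buffers the phenoxides so that the hindered pivalate is neither cleaved nor transferred.

Step 14
Reactants: 15 5-hydroxy-2-[(3R)-7-hydroxy-3,4-dihydro-2H-chromen-3-yl]phenyl pivalate; 16 prenyl bromide (1-bromo-3-methylbut-2-ene)
Product: 17 5-[(3-methylbut-2-en-1-yl)oxy]-2-[(3R)-7-[(3-methylbut-2-en-1-yl)oxy]-3,4-dihydro-2H-chromen-3-yl]phenyl pivalate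
Conditions: prenyl bromide (2.4 equiv in all), K2CO3, acetone, reflux
Reagents that add atoms: prenyl bromide (second equivalent, for the second phenol), CC(C)=CCBr
Why: Twofold Williamson etherification: each of the two phenols (O7 and O4') takes up one molecule of prenyl bromide by SN2 at the primary allylic carbon, so two equivalents of the bromide are consumed. The weak carbonate base leaves the aryl pivalate intact.

Step 15
Reactants: 17 5-[(3-methylbut-2-en-1-yl)oxy]-2-[(3R)-7-[(3-methylbut-2-en-1-yl)oxy]-3,4-dihydro-2H-chromen-3-yl]phenyl pivalate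
Product: 18 5-hydroxy-2-[(3R)-7-hydroxy-6-(2-methylbut-3-en-2-yl)-3,4-dihydro-2H-chromen-3-yl]-4-(2-methylbut-3-en-2-yl)phenyl pivalate
Conditions: N,N-diethylaniline, 190 °C, sealed tube, argon
Reagents that add atoms: none
Why: Twofold aromatic Claisen rearrangement: each [3,3]-sigmatropic shift delivers a prenyl group with allylic inversion to an ortho carbon and tautomerisation restores the phenol, which creates both 1,1-dimethylallyl groups. The flanked ortho positions C8 and C3' would have to accept a quaternary carbon between two oxygen substituents and are disfavoured, as in known 2-alkoxy-4-prenyloxyarenes, and the para positions C4a and C1' are blocked. The amine solvent suppresses acid-catalysed closure of the product phenols onto the new alkenes.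

Step 16
Reactants: 18 5-hydroxy-2-[(3R)-7-hydroxy-6-(2-methylbut-3-en-2-yl)-3,4-dihydro-2H-chromen-3-yl]-4-(2-methylbut-3-en-2-yl)phenyl pivalate
Product: 19 manuifolin E, 4-[(3R)-7-hydroxy-6-(2-methylbut-3-en-2-yl)-3,4-dihydro-2H-chromen-3-yl]-6-(2-methylbut-3-en-2-yl)benzene-1,3-diol
Conditions: LiAlH4, THF, 0 °C to rt; aq. potassium sodium tartrate
Reagents that add atoms: none
Why: Reductive cleavage of the aryl pivalate by hydride is non-acidic, so the ortho-(1,1-dimethylallyl)phenols are not cyclised; the isolated vinyl groups and C3 are untouched.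

## Compound list

1 | 2,4-dihydroxybenzaldehyde | O=Cc1ccc(O)cc1O | starting material
2 | 2-hydroxy-4-(triisopropylsilyloxy)benzaldehyde | O=Cc1ccc(O[Si](C(C)C)(C(C)C)C(C)C)cc1O | intermediate
3 | 2-formyl-5-(triisopropylsilyloxy)phenyl 2,2-dimethylpropanoate | O=Cc1ccc(O[Si](C(C)C)(C(C)C)C(C)C)cc1OC(=O)C(C)(C)C | intermediate
4 | 2-(hydroxymethyl)-5-(triisopropylsilyloxy)phenyl 2,2-dimethylpropanoate | OCc1ccc(O[Si](C(C)C)(C(C)C)C(C)C)cc1OC(=O)C(C)(C)C | intermediate
5 | 2,4-dihydroxyphenylacetic acid | OC(=O)Cc1ccc(O)cc1O | starting material
6 | methyl 2-(2,4-dihydroxyphenyl)acetate | COC(=O)Cc1ccc(O)cc1O | intermediate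
7 | methyl 2-[2-hydroxy-4-(triisopropylsilyloxy)phenyl]acetate | COC(=O)Cc1ccc(O[Si](C(C)C)(C(C)C)C(C)C)cc1O | intermediate
8 | methyl 2-[2-{[2-(2,2-dimethylpropanoyloxy)-4-(triisopropylsilyloxy)phenyl]methoxy}-4-(triisopropylsilyloxy)phenyl]acetate | COC(=O)Cc1ccc(O[Si](C(C)C)(C(C)C)C(C)C)cc1OCc1ccc(O[Si](C(C)C)(C(C)C)C(C)C)cc1OC(=O)C(C)(C)C | intermediate
9 | methyl 2-diazo-2-[2-{[2-(2,2-dimethylpropanoyloxy)-4-(triisopropylsilyloxy)phenyl]methoxy}-4-(triisopropylsilyloxy)phenyl]acetate | COC(=O)C(=[N+]=[N-])c1ccc(O[Si](C(C)C)(C(C)C)C(C)C)cc1OCc1ccc(O[Si](C(C)C)(C(C)C)C(C)C)cc1OC(=O)C(C)(C)C | intermediate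
10 | methyl (2R,3S)-2-[2-(2,2-dimethylpropanoyloxy)-4-(triisopropylsilyloxy)phenyl]-6-(triisopropylsilyloxy)-2,3-dihydro-1-benzofuran-3-carboxylate | COC(=O)[C@H]1c2ccc(O[Si](C(C)C)(C(C)C)C(C)C)cc2O[C@H]1c3ccc(O[Si](C(C)C)(C(C)C)C(C)C)cc3OC(=O)C(C)(C)C | intermediate
11 | 2-[(2R,3R)-3-(hydroxymethyl)-6-(triisopropylsilyloxy)-2,3-dihydro-1-benzofuran-2-yl]-5-(triisopropylsilyloxy)phenol | OC[C@H]1c2ccc(O[Si](C(C)C)(C(C)C)C(C)C)cc2O[C@H]1c3ccc(O[Si](C(C)C)(C(C)C)C(C)C)cc3O | intermediate
12 | (6aR,11aR)-3,9-bis(triisopropylsilyloxy)-6a,11a-dihydro-6H-[1]benzofuro[3,2-c]chromene | C1[C@H]2c3ccc(O[Si](C(C)C)(C(C)C)C(C)C)cc3O[C@H]2c4ccc(O[Si](C(C)C)(C(C)C)C(C)C)cc4O1 | intermediate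
13 | 2-[(3R)-7-(triisopropylsilyloxy)-3,4-dihydro-2H-chromen-3-yl]-5-(triisopropylsilyloxy)phenol | CC(C)[Si](C(C)C)(C(C)C)Oc1ccc2c(c1)OC[C@@H](c1ccc(O[Si](C(C)C)(C(C)C)C(C)C)cc1O)C2 | intermediate
14 | 5-(triisopropylsilyloxy)-2-[(3R)-7-(triisopropylsilyloxy)-3,4-dihydro-2H-chromen-3-yl]phenyl 2,2-dimethylpropanoate | CC(C)[Si](C(C)C)(C(C)C)Oc1ccc2c(c1)OC[C@@H](c1ccc(O[Si](C(C)C)(C(C)C)C(C)C)cc1OC(=O)C(C)(C)C)C2 | intermediate
15 | 5-hydroxy-2-[(3R)-7-hydroxy-3,4-dihydro-2H-chromen-3-yl]phenyl 2,2-dimethylpropanoate | Oc1ccc2c(c1)OC[C@@H](c1ccc(O)cc1OC(=O)C(C)(C)C)C2 | intermediate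
16 | prenyl bromide (1-bromo-3-methylbut-2-ene) | CC(C)=CCBr | starting material
17 | 5-[(3-methylbut-2-en-1-yl)oxy]-2-[(3R)-7-[(3-methylbut-2-en-1-yl)oxy]-3,4-dihydro-2H-chromen-3-yl]phenyl 2,2-dimethylpropanoate | CC(C)=CCOc1ccc2c(c1)OC[C@@H](c1ccc(OCC=C(C)C)cc1OC(=O)C(C)(C)C)C2 | intermediate
18 | 5-hydroxy-2-[(3R)-7-hydroxy-6-(2-methylbut-3-en-2-yl)-3,4-dihydro-2H-chromen-3-yl]-4-(2-methylbut-3-en-2-yl)phenyl 2,2-dimethylpropanoate | C=CC(C)(C)c1cc2c(cc1O)OC[C@@H](c1cc(C(C)(C)C=C)c(O)cc1OC(=O)C(C)(C)C)C2 | intermediate
19 | manuifolin E, 4-[(3R)-7-hydroxy-6-(2-methylbut-3-en-2-yl)-3,4-dihydro-2H-chromen-3-yl]-6-(2-methylbut-3-en-2-yl)benzene-1,3-diol | C=CC(C)(C)c1cc2c(cc1O)OC[C@@H](c1cc(C(C)(C)C=C)c(O)cc1O)C2 | target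

## Step count and least certain steps

Total: 16 steps. Longest linear sequence: 14 steps (steps 1–3 and 6–16); the ring B branch (steps 4 and 5) joins at step 6.

**Step 8 (key step).** The most likely failure is erosion of enantio- and cis-selectivity, because the ortho-pivaloyloxy group on the inserting benzyl carbon crowds the catalyst pocket. Material may also be lost by carbene dimerisation or by aromatic cycloaddition into ring A.

Fallback: the C3–C4 bond would be made by oxazolidinone-auxiliary (Evans) enolate alkylation in place of carbenoid insertion. It sets out from phenol 7 and alcohol 4 and returns to the route at isoflavan 13.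
- Phenol 7 is benzylated (BnBr, K2CO3, acetone) to methyl 2-[2-(benzyloxy)-4-(triisopropylsilyloxy)phenyl]acetate F1.
- F1 is saponified (LiOH, THF–H2O, 0 °C) to 2-[2-(benzyloxy)-4-(triisopropylsilyloxy)phenyl]acetic acid F2.
- F2 is coupled with (R)-4-benzyl-1,3-oxazolidin-2-one (PivCl, Et3N, LiCl, THF, −20 °C to rt) to give the imide (4R)-4-benzyl-3-{2-[2-(benzyloxy)-4-(triisopropylsilyloxy)phenyl]acetyl}-1,3-oxazolidin-2-one F3.
- Alcohol 4 is converted by the Appel reaction (CBr4, PPh3, CH2Cl2, 0 °C) into 2-(bromomethyl)-5-(triisopropylsilyloxy)phenyl pivalate F4.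
- F3 is deprotonated (NaN(SiMe3)2, THF, −78 °C) and alkylated by F4 on the face away from the auxiliary benzyl group to give (4R)-4-benzyl-3-[(2R)-2-[2-(benzyloxy)-4-(triisopropylsilyloxy)phenyl]-3-[2-(pivaloyloxy)-4-(triisopropylsilyloxy)phenyl]propanoyl]-1,3-oxazolidin-2-one F5.
- LiAlH4 (THF, 0 °C) removes the auxiliary reductively and cleaves the pivalate to give 2-[(2R)-2-[2-(benzyloxy)-4-(triisopropylsilyloxy)phenyl]-3-hydroxypropyl]-5-(triisopropylsilyloxy)phenol F6.
- Mitsunobu closure, in which only O1 is free, gives (3R)-3-[2-(benzyloxy)-4-(triisopropylsilyloxy)phenyl]-7-(triisopropylsilyloxy)chroman F7.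
- Hydrogenolysis of the benzyl ether (H2, Pd/C) gives 13.

**Step 15.** The most likely failure is regiochemical leakage to C8 or C3'; ring B is the weaker case because its meta substituent is an acyloxy and not an alkoxy group. A second failure is abnormal Claisen rearrangement or ring closure of the free ortho-(1,1-dimethylallyl)phenols at the reaction temperature.

Fallback: the rearrangement is run with in situ O-acylation so that no free phenol exists at high temperature, and the route is rejoined only at the target. Setting out from 17, heating with Ac2O and NaOAc in N,N-diethylaniline at 190 °C should give 5-acetoxy-2-[(3R)-7-acetoxy-6-(2-methylbut-3-en-2-yl)-3,4-dihydro-2H-chromen-3-yl]-4-(2-methylbut-3-en-2-yl)phenyl pivalate F8. One global reductive deacylation of F8 (LiAlH4, THF, 0 °C) then gives 19 directly, bypassing 18.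

**Step 5.** The most likely failure is incomplete site selectivity, with silylation at the 2-hydroxyl or at both hydroxyls, since the two phenols of 6 differ only by one ortho substituent.

Fallback: the 2-hydroxyl is masked as a lactone. Setting out from acid 5, acid-catalysed lactonisation (TsOH cat., toluene, reflux, water separator) gives 6-hydroxy-1-benzofuran-2(3H)-one F9. Silylation of its only hydroxyl (TIPSCl, imidazole) gives 6-(triisopropylsilyloxy)-1-benzofuran-2(3H)-one F10. Methanolysis (MeOH, Et3N, rt) opens the lactone and returns to 7.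

**Step 6.** The most likely failure is ionisation of the activated alkoxyphosphonium derived from 4 (para-silyloxy group, neighbouring ortho-acyloxy group), leading to acyl transfer or C-alkylation of the phenol in place of O-alkylation.

Fallback: the redox condensation is replaced by a Williamson alkylation with a preformed halide. Setting out from 4, MsCl, Et3N and LiCl in THF give 2-(chloromethyl)-5-(triisopropylsilyloxy)phenyl pivalate F11, which alkylates the potassium phenoxide of 7 (K2CO3, KI cat., acetone) and returns to 8.

## Further compounds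

F1 | step 8 | methyl 2-[2-(benzyloxy)-4-(triisopropylsilyloxy)phenyl]acetate | COC(=O)Cc1ccc(O[Si](C(C)C)(C(C)C)C(C)C)cc1OCc1ccccc1
F2 | step 8 | 2-[2-(benzyloxy)-4-(triisopropylsilyloxy)phenyl]acetic acid | OC(=O)Cc1ccc(O[Si](C(C)C)(C(C)C)C(C)C)cc1OCc1ccccc1
F3 | step 8 | (4R)-4-benzyl-3-{2-[2-(benzyloxy)-4-(triisopropylsilyloxy)phenyl]acetyl}-1,3-oxazolidin-2-one | O=C(Cc1ccc(O[Si](C(C)C)(C(C)C)C(C)C)cc1OCc1ccccc1)N1[C@H](Cc2ccccc2)COC1=O
F4 | step 8 | 2-(bromomethyl)-5-(triisopropylsilyloxy)phenyl 2,2-dimethylpropanoate | BrCc1ccc(O[Si](C(C)C)(C(C)C)C(C)C)cc1OC(=O)C(C)(C)C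
F5 | step 8 | (4R)-4-benzyl-3-[(2R)-2-[2-(benzyloxy)-4-(triisopropylsilyloxy)phenyl]-3-[2-(2,2-dimethylpropanoyloxy)-4-(triisopropylsilyloxy)phenyl]propanoyl]-1,3-oxazolidin-2-one | O=C([C@H](Cc1ccc(O[Si](C(C)C)(C(C)C)C(C)C)cc1OC(=O)C(C)(C)C)c1ccc(O[Si](C(C)C)(C(C)C)C(C)C)cc1OCc1ccccc1)N1[C@H](Cc2ccccc2)COC1=O
F6 | step 8 | 2-[(2R)-2-[2-(benzyloxy)-4-(triisopropylsilyloxy)phenyl]-3-hydroxypropyl]-5-(triisopropylsilyloxy)phenol | OC[C@H](Cc1ccc(O[Si](C(C)C)(C(C)C)C(C)C)cc1O)c1ccc(O[Si](C(C)C)(C(C)C)C(C)C)cc1OCc1ccccc1
F7 | step 8 | (3R)-3-[2-(benzyloxy)-4-(triisopropylsilyloxy)phenyl]-7-(triisopropylsilyloxy)-3,4-dihydro-2H-chromene | CC(C)[Si](C(C)C)(C(C)C)Oc1ccc2c(c1)OC[C@@H](c1ccc(O[Si](C(C)C)(C(C)C)C(C)C)cc1OCc1ccccc1)C2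
F8 | step 15 | 5-acetoxy-2-[(3R)-7-acetoxy-6-(2-methylbut-3-en-2-yl)-3,4-dihydro-2H-chromen-3-yl]-4-(2-methylbut-3-en-2-yl)phenyl 2,2-dimethylpropanoate | C=CC(C)(C)c1cc2c(cc1OC(C)=O)OC[C@@H](c1cc(C(C)(C)C=C)c(OC(C)=O)cc1OC(=O)C(C)(C)C)C2
F9 | step 5 | 6-hydroxy-1-benzofuran-2(3H)-one | O=C1Cc2ccc(O)cc2O1
F10 | step 5 | 6-(triisopropylsilyloxy)-1-benzofuran-2(3H)-one | O=C1Cc2ccc(O[Si](C(C)C)(C(C)C)C(C)C)cc2O1
F11 | step 6 | 2-(chloromethyl)-5-(triisopropylsilyloxy)phenyl 2,2-dimethylpropanoate | ClCc1ccc(O[Si](C(C)C)(C(C)C)C(C)C)cc1OC(=O)C(C)(C)C
A1 | alternative 1 | (3R)-7-[(3-methylbut-2-en-1-yl)oxy]-3-{4-[(3-methylbut-2-en-1-yl)oxy]-2-{[2-(trimethylsilyl)ethoxy]methoxy}phenyl}-3,4-dihydro-2H-chromene | CC(C)=CCOc1ccc2c(c1)OC[C@@H](c1ccc(OCC=C(C)C)cc1OCOCC[Si](C)(C)C)C2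
A2 | alternative 1 | 2'-O-SEM manuifolin E, (3R)-3-[4-hydroxy-5-(2-methylbut-3-en-2-yl)-2-{[2-(trimethylsilyl)ethoxy]methoxy}phenyl]-6-(2-methylbut-3-en-2-yl)-3,4-dihydro-2H-chromen-7-ol | C=CC(C)(C)c1cc2c(cc1O)OC[C@@H](c1cc(C(C)(C)C=C)c(O)cc1OCOCC[Si](C)(C)C)C2
A3 | alternative 2 | 4-(2-methylbut-3-en-2-yl)benzene-1,3-diol | C=CC(C)(C)c1ccc(O)cc1O
A4 | alternative 2 | 2-[2,4-bis(tert-butyldimethylsilyloxy)-5-(2-methylbut-3-en-2-yl)phenyl]prop-2-enal | C=C(C=O)c1cc(C(C)(C)C=C)c(O[Si](C)(C)C(C)(C)C)cc1O[Si](C)(C)C(C)(C)C
A5 | alternative 2 | (3R)-3-[2,4-bis(tert-butyldimethylsilyloxy)-5-(2-methylbut-3-en-2-yl)phenyl]-6-(2-methylbut-3-en-2-yl)-3,4-dihydro-2H-chromene-2,7-diol (lactol, both C2 epimers) | C=CC(C)(C)c1cc2c(cc1O)OC(O)[C@@H](c1cc(C(C)(C)C=C)c(O[Si](C)(C)C(C)(C)C)cc1O[Si](C)(C)C(C)(C)C)C2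
A6 | alternative 3 | vinylboronic acid pinacol ester, 2-ethenyl-4,4,5,5-tetramethyl-1,3,2-dioxaborolane | C=CB1OC(C)(C)C(C)(C)O1
A7 | alternative 3 | {4-(benzyloxy)-2-{[2-(trimethylsilyl)ethoxy]methoxy}phenyl}lithium | [Li]c1ccc(OCc2ccccc2)cc1OCOCC[Si](C)(C)C
A8 | alternative 3 | 2,4-bis(benzyloxy)-1-bromobenzene | Brc1ccc(OCc2ccccc2)cc1OCc1ccccc1
A9 | alternative 3 | 2-[(1R)-1-{4-(benzyloxy)-2-{[2-(trimethylsilyl)ethoxy]methoxy}phenyl}-2-[2,4-bis(benzyloxy)phenyl]ethyl]-4,4,5,5-tetramethyl-1,3,2-dioxaborolane | CC1(C)OB(OC1(C)C)[C@@H](c1ccc(OCc2ccccc2)cc1OCOCC[Si](C)(C)C)Cc1ccc(OCc2ccccc2)cc1OCc1ccccc1
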